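**The clock.** No constant is given, so I read one from the runs and work with the fraction left, not the fraction made.

the same everywhere: free catalyst 0.1 mol%
- elm: starting material 2 mM; second substrate 1 equiv; reagent 0.50 equiv; run made earlier
- ash: starting material 1.3 mM; second substrate 1 equiv; reagent 0.50 equiv; run made earlier
- birch: starting material 3 mM; second substrate 1 equiv; reagent 0.50 equiv; run made earlier
- amber: starting material 2.0 mM; second substrate 1.00 equiv (fed, over 2.0 min); reagent 0.500 equiv; all else is in the flask from the start; the feed brings no volume worth counting; time 2.5 min
- red: starting material 2.0 mM; second substrate 1.00 equiv; reagent 0.500 equiv (fed, over 2.0 min); all else is in the flask from the start; the feed brings no volume worth counting; time 2.5 min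
- ochre: starting material 2.0 mM; second substrate 1.00 equiv; reagent 0.500 equiv; everything together at the start; time 2.5 min
- blue: starting material 2.0 mM; second substrate 1.00 equiv (in portions, 4, over 2.0 min); reagent 0.500 equiv; first portion at the start, last at 2.0 min; time 2.5 min

elm run (percent of the starting material charged): time / min: target / % = 0.200: 11.3; 0.417: 20.9; 0.667: 27.0; 1.33: 35.1; 2.50: 37.4

ash run (percent of the starting material charged): time / s: target / % = 10.0: 7.0; 20.0: 13.8; 30.0: 18.4; 60.0: 29.0; 120: 37.6

birch run (percent of the starting material charged): time / s: target / % = 10.0: 12.5; 20.0: 21.0; 30.0: 26.1; 60.0: 32.9; 120: 34.5

(each reading ± 0.3 percentage points)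

- amounts and yields of target count crystals too
- given per volume of solution although it is solid: crystals
- the earlier runs were read with a standard deviation of 0.3 percentage points
- candidate steps: crystals <-> target; reagent + catalyst intermediate A -> free catalyst + target; starting material + free catalyst <-> catalyst intermediate A; second substrate + free catalyst <-> catalyst intermediate B; reagent + catalyst intermediate B -> free catalyst + second product

- which flask leads in amount of target, in percent of the starting material charged ("all alike" within 1.5 percentage points) (amber / red / ochre / blue / all alike)
- how much target is there at the end, in percent of the starting material charged: amber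
- how much target is there at the end, in percent of the starting material charged: red
- how much target is there at the end, in percent of the starting material charged: ochre
- how much target is there at the end, in percent of the starting material charged: blue

Reagent, at 0.500 equiv, is the limiting reagent. In elm I take the target still to come, as a share of the last reading, for the fraction of reagent left, which assumes a steady split between products. The negative logarithm of that fraction, divided by the time, gives 1.92 min⁻¹ at the third reading and 1.80 min⁻¹ at the first. I carry the former as the reagent clock, the pseudo-first-order rate constant of reagent. In birch the clock reads 2.83 min⁻¹, faster than elm by a factor of 1.47, while the concentration rose by a factor of 1.50 at equal loading. So I scale the clock with concentration.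

**The slowing.** I see one slowing, the fall of reagent, and the rate halves every 0.361 min. By 2.5 min this clock puts the rate in elm at 0.823% of its start, so I expect ochre, which has elm's recipe, at about elm's last reading of 37.4%.

**The feeds.** In amber reagent is present from the start, and one half-life on this clock is shorter than the feed: it takes up 18.1% of the feed time. For red, I reckon that a steady feed against this clock leaves 9.77% of the reagent at 2.5 min, which puts the share used at 90.2%.

**The forecast.** It names amber as leader, with 45.5% (42.5% to 48%), blue 44%, ochre 37.5% and red 32.5%. On red it says “leaving reagent unconsumed at 2.5 min” and counts about 80% used, which is less than my reckoning.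

**The result.** Amber leads with 47.2%, then blue 45.3%, red 40.3% and ochre 37.5%.

    crystals ⇌ target, rate k1*(cs1 - [target]) while solid is left; crystals form when [target] > cs1 (solubility = 0.690 mM, k = 1.50 s⁻¹)
    reagent + catalyst intermediate A → free catalyst + target (k = 20000 L mol⁻¹ s⁻¹)
    starting material + free catalyst ⇌ catalyst intermediate A (K = 87000 L mol⁻¹, k = 40000 L mol⁻¹ s⁻¹)
    second substrate + free catalyst ⇌ catalyst intermediate B (K = 1100 L mol⁻¹, k = 8.80 × 10⁵ L mol⁻¹ s⁻¹)
    reagent + catalyst intermediate B → free catalyst + second product (k = 23000 L mol⁻¹ s⁻¹)

**The comparison.** In amber the half-life of reagent by the target-forming step, at 0.336 min, is 0.36 min, shorter than the 2.0 min feed. Half of the turnover of that step up to 2.5 min is done by 0.337 min, at 16.9% of the feed time, and amber ends with second product at 0.0526 mM against 0.247 mM in ochre. In red the clock gave 9.77% of the reagent left, and the flask holds 6.77% of its charge. For amber's neighbour at 0.50 mM starting material, the scaled clock leaves 30.1% of the reagent, and that flask holds 28.1% of its charge.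

The data stem from a simulated flask from invented constants; scatter was added.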